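Reading this flask off the clock is the trap: in the south-east run J stays between 24.0% and 27.0% from 1.50 h to 12.0 h while X climbs from 15.5% to 43.4%. So you plot J against r, the part of the Q charged not yet in J or X.

| flask | Q | G | remark | time |
|---|---|---|---|---|
| north-east | 0.025 M | 0.050 M | run made earlier |  |
| south-east | 0.038 M | 0.050 M | run made earlier |  |
| west | 0.050 M | 0.075 M | run made earlier |  |
| flask | 0.050 M | 0.0500 M |  | 10 h |

| run | time / h | J / % | X / % |
|---|---|---|---|
| north-east | 1.50 | 25.3 | 17.2 |
| north-east | 3.00 | 26.1 | 33.7 |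
| north-east | 5.00 | 24.0 | 46.5 |
| north-east | 6.00 | 22.1 | 50.9 |
| north-east | 8.00 | 19.8 | 57.6 |
| north-east | 10.0 | 19.0 | 61.7 |
| north-east | 12.0 | 17.6 | 63.9 |
| south-east | 1.50 | 25.0 | 15.5 |
| south-east | 3.00 | 27.0 | 27.7 |
| south-east | 5.00 | 26.4 | 35.3 |
| south-east | 6.00 | 25.0 | 38.1 |
| south-east | 8.00 | 25.3 | 42.2 |
| south-east | 10.0 | 25.0 | 42.6 |
| south-east | 12.0 | 24.0 | 43.4 |
| west | 1.00 | 25.8 | 15.3 |
| west | 3.00 | 25.6 | 38.6 |
| west | 6.00 | 23.1 | 50.9 |
| west | 8.00 | 21.0 | 52.4 |
| west | 12.0 | 20.5 | 54.8 |

(scatter of a reading: 0.5 percentage points)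

* equivalents of G to Q, everything else as given, that leave most J at 10 h
* the amount of J then, in percent of the Q charged
* the amount of J with the amounts as given

Take Q + G to J and J + G to X: both steps run on cG, so on that scheme cG cancels and J follows one curve in r. At the start each G makes one J, so J rises one for one as r falls. Late on, J falls in step with r, as r over (s minus one). Joining the ends gives r to the power s, minus r, all over (one minus s), which tops where J equals r/s. South-east tops near 3.00 h, so that reading gives s = 1.68, an apparent selectivity factor: the fractional rate at which J is used over the fractional rate at which r falls. My peak therefore stands at r = 46.6% with J = 27.8%, and it costs 0.790 equiv of G, one per J and two per X.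

But by 12.0 h south-east shows 0.00790 M of G in neither product. Allowing that loss in the flask, I would charge 0.948 equiv, and the given 1.00 equiv lands just past the peak.

The forecast, a little lower, says 0.93 equiv, 27% at best and 26.6% as charged, holding that “G is also lost to a side route”.

The flask gives 26.7% as charged and 27.0% at 0.877 equiv.

    Q + G → J + E (k = 0.00330 L mol⁻¹ s⁻¹)
    G + J → X + E (k = 0.00450 L mol⁻¹ s⁻¹)
    Q → Z (k = 1.10 × 10⁻⁷ s⁻¹)
    Q ⇌ L (K = 0.290, k = 0.00580 s⁻¹)
    G → D (k = 1.60 × 10⁻⁵ s⁻¹)

At 10.0 h the flask's G, the limiting reagent, is down to 0.694% of its charge against Q at 32.7%. Its uptake of 0.886 equiv stands past w. The neighbour charged with 0.013 M has r = 80.3%, where the curve with s gives 16.4%, and it holds 16.2% of J.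

The numbers in the tables are calculated with made-up constants; scatter was added.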